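**Assumptions:** (2S)-Liquiritigenin is purchased as the chiral building block. I checked the CIP assignment of the target's stereocentre and it is (2S), which matches natural (S)-flavanones. The C6 and C8 prenyls are installed in two successive rounds; whichever position the first round hits, the second round fills the other, so a regioisomer mixture converges.

## Retrosynthetic overview
1. The target (8) is the 6,8,3'-triprenyl pattern on (2S)-liquiritigenin (1), so no ring is built. The flavanone ring and its C2 stereocentre come from 1 and are never touched.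
2. Each normal prenyl group comes from an aromatic Claisen [3,3] rearrangement of an aryl 1,1-dimethylallyl ether. These ethers are made by tertiary-propargyl etherification followed by Lindlar semihydrogenation. A prenyl aryl ether would give the wrong "reverse" prenyl.
3. Round 1 alkylates only the acidic 7-OH and installs the first A-ring prenyl (C8, or C6).
4. Round 2 alkylates both remaining phenols, and one double Claisen installs the remaining A-ring prenyl and the 3'-prenyl together.

## Forward route

**Step 1**
Reactants: 1 (2S)-liquiritigenin; 2 3-chloro-3-methylbut-1-yne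
Product: 3 (2S)-2-(4-hydroxyphenyl)-7-[(2-methylbut-3-yn-2-yl)oxy]chroman-4-one
Conditions: 2 (1.2 equiv), K2CO3 (1.1 equiv), KI (0.1 equiv), CuI (0.05 equiv), acetone, 40 °C
Reagents that add atoms: 3-chloro-3-methylbut-1-yne, CC(C)(Cl)C#C
Why: The 7-OH is a vinylogous acid (pKa ≈ 7.5) and is far more acidic than the 4'-OH (pKa ≈ 10), so one equivalent of mild base gives selective Cu-assisted O-propargylation; C2 is not involved and the mild base limits retro-oxa-Michael racemisation.

**Step 2**
Reactants: 3
Product: 4 (2S)-2-(4-hydroxyphenyl)-7-[(2-methylbut-3-en-2-yl)oxy]chroman-4-one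
Conditions: H2 (1 atm), Lindlar catalyst, quinoline, EtOAc, rt
Reagents that add atoms: none (H2 adds only hydrogen)
Why: Poisoned Pd reduces the terminal alkyne to the terminal alkene without touching the ketone or the benzylic C2–O bond; no stereocentre is created or affected.

**Step 3**
Reactants: 4
Product: 5 (2S)-7-hydroxy-2-(4-hydroxyphenyl)-8-(3-methylbut-2-en-1-yl)chroman-4-one (major; the 6-prenyl regioisomer is a minor by-product)
Conditions: PhMe, 110 °C, sealed tube, BHT, 12–24 h (raise to 140 °C in xylenes if slow)
Reagents that add atoms: none
Why: This is the key step, an aromatic Claisen [3,3] rearrangement. The strained tertiary allyl aryl ether transfers its terminal CH2 to the ortho carbon, giving a normal prenyl group after rearomatisation. C8 is favoured because the C7–C8 bond has higher double-bond character. Any C6 isomer carries through and converges at Step 6.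

**Step 4**
Reactants: 5; 2 3-chloro-3-methylbut-1-yne
Product: 6 (2S)-7-[(2-methylbut-3-yn-2-yl)oxy]-2-{4-[(2-methylbut-3-yn-2-yl)oxy]phenyl}-8-prenylchroman-4-one
Conditions: 2 (4 equiv), K2CO3 (3 equiv), KI (0.2 equiv), CuI (0.1 equiv), acetone/DMF, 40–50 °C
Reagents that add atoms: 3-chloro-3-methylbut-1-yne, CC(C)(Cl)C#C
Why: Excess reagent drives Cu-assisted propargylation of both phenols, so no selectivity between them is needed; the configuration at C2 is unchanged.

**Step 5**
Reactants: 6
Product: 7 (2S)-7-[(2-methylbut-3-en-2-yl)oxy]-2-{4-[(2-methylbut-3-en-2-yl)oxy]phenyl}-8-prenylchroman-4-one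
Conditions: H2 (1 atm), Lindlar catalyst, quinoline, EtOAc, rt
Reagents that add atoms: none (H2 adds only hydrogen)
Why: Semihydrogenation of both terminal alkynes; the existing trisubstituted prenyl alkene is inert under these conditions.

**Step 6**
Reactants: 7
Product: 8 target, (2S)-7,4'-dihydroxy-6,8,3'-tris(3-methylbut-2-en-1-yl)flavanone
Conditions: PhMe, 110 °C (or xylenes, 140 °C), sealed tube, BHT
Reagents that add atoms: none
Why: A double aromatic Claisen [3,3] rearrangement. The 7-O ether migrates to the only free ortho position (C6) and the 4'-O ether migrates to C3'. Both give normal prenyl groups and free phenols, and no new stereocentre forms.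

## Compound list
1 | (2S)-liquiritigenin, (2S)-7-hydroxy-2-(4-hydroxyphenyl)chroman-4-one | Oc1ccc(cc1)[C@@H]2CC(=O)c3ccc(O)cc3O2 | starting material
2 | 3-chloro-3-methylbut-1-yne | CC(C)(Cl)C#C | starting material
3 | 7-O-(1,1-dimethylpropargyl)liquiritigenin | Oc1ccc(cc1)[C@@H]2CC(=O)c3ccc(OC(C)(C)C#C)cc3O2 | intermediate
4 | 7-O-(1,1-dimethylallyl)liquiritigenin | Oc1ccc(cc1)[C@@H]2CC(=O)c3ccc(OC(C)(C)C=C)cc3O2 | intermediate
5 | 8-prenylliquiritigenin | Oc1ccc(cc1)[C@@H]2CC(=O)c3ccc(O)c(CC=C(C)C)c3O2 | intermediate
6 | 7,4'-bis-O-(1,1-dimethylpropargyl)-8-prenylliquiritigenin | C#CC(C)(C)Oc1ccc(cc1)[C@@H]2CC(=O)c3ccc(OC(C)(C)C#C)c(CC=C(C)C)c3O2 | intermediate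
7 | 7,4'-bis-O-(1,1-dimethylallyl)-8-prenylliquiritigenin | C=CC(C)(C)Oc1ccc(cc1)[C@@H]2CC(=O)c3ccc(OC(C)(C)C=C)c(CC=C(C)C)c3O2 | intermediate
8 | (2S)-6,8,3'-triprenyl-7,4'-dihydroxyflavanone | CC(C)=CCc1cc([C@@H]2CC(=O)c3cc(CC=C(C)C)c(O)c(CC=C(C)C)c3O2)ccc1O | target

**Total steps:** 6. **Longest linear sequence:** 6 (from 1).

## Three steps most likely to fail
1. **Step 4, alkylation of the hindered 7-OH (next to the 8-prenyl) with a tertiary propargyl chloride.** This step is prone to elimination to the enyne and to base-mediated C2 racemisation. Fallback: brominate C6 of 5 with NBS, then do a Pd-catalysed cross-coupling with prenyl-9-BBN, and prenylate C3' by the same two-stage approach.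
2. **Steps 3 and 6, thermal Claisen of tertiary allyl aryl ethers.** Competing ionisation to a prenyl cation (giving chromans or O→C scrambling), a C6/C8 mixture, or thermal racemisation are the risks. Fallback: direct ortho-C-prenylation of the phenols as their magnesium phenoxides with prenyl bromide, instead of a sigmatropic rearrangement.
3. **Steps 2 and 5, Lindlar semihydrogenation of terminal alkynes.** Over-reduction to the saturated isopentyl ether is the risk. Fallback: make the 1,1-dimethylallyl ethers directly from the phenol and 2-methylbut-3-en-2-yl trichloroacetimidate with catalytic Lewis acid, which avoids the alkyne stage.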